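**Retrosynthetic overview**
1. The target has one ring and one stereocentre, and both are made in a single operation on the complete acyclic C20 chain. All-E geranylgeraniol (1) is cyclized at its head: protonation of the terminal 14,15-olefin, C10–C15 bond formation to tertiary cation 2, and loss of a proton from the C11 methyl give (S)-trixagol (3).
2. The C10–C15 ring bond is the only C–C disconnection; no C–C bond is made before or after it.
3. The ester C–O bond is the only other disconnection: 3 and Meldrum's acid (4) give, through hemiketal ester 5, the free hydrogen malonate 6 (target) without a protecting group.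
4. Ring order: the cyclohexane ring is the only ring and is formed in step 1, before the acylation.

Assumption: all-E geranylgeraniol (bulk annatto-derived material, purified once on silica) is taken as a cheap commercial starting material; locants C1–C15 are those of geranylgeraniol (C1 = CH2OH).

**Step 1**
Reactants: 1 (2E,6E,10E)-geranylgeraniol
Product: 3 (S)-trixagol = (2E,6E)-9-[(1S)-2,2-dimethyl-6-methylidenecyclohexyl]-3,7-dimethylnona-2,6-dien-1-ol, via enzyme-bound tertiary cyclohexyl cation 2 (not isolated)
Conditions: squalene–hopene cyclase from Alicyclobacillus acidocaldarius, D377C-type monocyclizing variant (E. coli whole cells), 5 mM 1, 0.2% Triton X-100, Na citrate buffer pH 6.0, 50 °C, 48–72 h; EtOAc extraction; AgNO3–SiO2 chromatography (unreacted 1 recycled; ee by chiral GC)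
Reagents that add atoms: none
Why: Proposed new method: enzymatic Brønsted-acid (class II terpene-cyclase type) cation–olefin monocyclization, in which the active-site Asp376 proton adds to C14 of the terminal isopropylidene of 1 held in the enzyme's chair fold, the 10,11-olefin closes the C10–C15 bond to give cation 2, and, because the D377C exchange removes the carboxylate that stabilises this A-ring cation for the next ring closure, 2 is quenched by proton loss from the C11 methyl to the exocyclic methylene; the (S) centre is set in the C–C bond-forming event by the same enforced fold that gives hopene its 5α-H/10β-methyl A ring; the closest known reactions are the monocyclization of squalene to 3-deoxyachilleol A by this variant class (same ring, same absolute sense), the cyclase-variant monocyclization of (E)-geranylacetone to (S)-γ-dihydroionone, and the acceptance of geranylgeraniol itself by the wild-type enzyme (which over-cyclizes it).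

**Step 2**
Reactants: 3 (S)-trixagol; 4 Meldrum's acid (2,2-dimethyl-1,3-dioxane-4,6-dione)
Product: 6 (S)-trixagol hydrogen malonate = 3-{[(2E,6E)-9-[(1S)-2,2-dimethyl-6-methylidenecyclohexyl]-3,7-dimethylnona-2,6-dien-1-yl]oxy}-3-oxopropanoic acid = target, via ring-opened hemiketal ester 5 (not isolated)
Conditions: 4 (1.05 equiv), toluene, 90 °C, 4 h; water wash; SiO2 chromatography (hexane/EtOAc, 0.5% AcOH)
Reagents that add atoms: Meldrum's acid, CC1(C)OC(=O)CC(=O)O1
Why: Acylative ring opening of the cyclic acylal Meldrum's acid by the primary allylic alcohol gives hemiketal ester 5, which expels acetone irreversibly and leaves the malonic half-ester directly; no stereocentre is formed or touched, and the weakly acidic, non-oxidising conditions leave the exocyclic methylene, both E-trisubstituted olefins and the allylic C–O bond intact.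

**Compound list**
1 | (2E,6E,10E)-geranylgeraniol, (2E,6E,10E)-3,7,11,15-tetramethylhexadeca-2,6,10,14-tetraen-1-ol | CC(C)=CCC/C(C)=C/CC/C(C)=C/CC/C(C)=C/CO | starting material
2 | enzyme-bound tertiary cation, 2-[(3E,7E)-9-hydroxy-3,7-dimethylnona-3,7-dien-1-yl]-1,3,3-trimethylcyclohexan-1-ylium, ring CH arranged in space as in 3 | C[C+]1CCCC(C)(C)[C@@H]1CC/C(C)=C/CC/C(C)=C/CO | intermediate
3 | (S)-trixagol, (2E,6E)-9-[(1S)-2,2-dimethyl-6-methylidenecyclohexyl]-3,7-dimethylnona-2,6-dien-1-ol | C=C1CCCC(C)(C)[C@@H]1CC/C(C)=C/CC/C(C)=C/CO | intermediate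
4 | Meldrum's acid, 2,2-dimethyl-1,3-dioxane-4,6-dione | CC1(C)OC(=O)CC(=O)O1 | starting material
5 | ring-opened hemiketal ester, 1-[(2E,6E)-9-[(1S)-2,2-dimethyl-6-methylidenecyclohexyl]-3,7-dimethylnona-2,6-dien-1-yl] 3-(2-hydroxypropan-2-yl) propanedioate | C=C1CCCC(C)(C)[C@@H]1CC/C(C)=C/CC/C(C)=C/COC(=O)CC(=O)OC(C)(C)O | intermediate
6 | (S)-trixagol hydrogen malonate, 3-{[(2E,6E)-9-[(1S)-2,2-dimethyl-6-methylidenecyclohexyl]-3,7-dimethylnona-2,6-dien-1-yl]oxy}-3-oxopropanoic acid | C=C1CCCC(C)(C)[C@@H]1CC/C(C)=C/CC/C(C)=C/COC(=O)CC(=O)O | target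

**Totals**
Total step count: 2. Longest linear sequence: 2 steps (1 → 3 → 6).

**Steps most likely to fail** (the route has only two steps, so both are ranked; there is no third)

1. Step 1 is the main risk. The monocyclizing variant may turn over the polar C20 alcohol slowly. It may also let part of cation 2 go on to labdane-type bicycles or cyclic ethers, or give some endocyclic olefin isomer.

   The fallback cyclizes a C13 substrate that cannot over-cyclize and then builds the chain with all-E control. It does not set out from a numbered compound of the route: in place of 1 it starts from commercial (E)-geranylacetone F1, and it comes back to the route at 3.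
   - A cyclase variant of the kind known for this substrate (whole cells, citrate buffer pH 6, 30–50 °C) monocyclizes it to (S)-γ-dihydroionone F2.
   - Kinetic enolization at the methyl group (LDA, THF, −78 °C) and trapping with ClP(O)(OEt)2 gives the terminal enol diethyl phosphate F3. It is not isolated but eliminated with a further 2.2 equiv of LDA to the terminal alkyne F4.
   - Zr-catalysed methylalumination (Me3Al, cat. Cp2ZrCl2, CH2Cl2, rt) gives the (E)-alkenylalane F5, and iodinolysis (I2, THF, −30 °C) gives the (E)-vinyl iodide F6.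
   - Zinc insertion into 4-bromo-1-(trimethylsilyl)but-1-yne gives [4-(trimethylsilyl)but-3-yn-1-yl]zinc bromide F7. Pd-catalysed Negishi coupling of it with the vinyl iodide (Pd(PPh3)4, THF, rt) gives the TMS-enyne F8.
   - K2CO3/MeOH gives the terminal enyne F9.
   - A second methylalumination gives the (1E,5E)-dienylalane F10. n-BuLi turns it into the lithium alanate F11, and paraformaldehyde hydroxymethylates this to 3. Both new olefins form by syn-carbometalation and are expected ≥98% E.

2. Step 2 runs hot and weakly acidic. Possible failures are incomplete conversion, decarboxylation of the half-ester to the acetate, or acid-promoted migration of the exocyclic olefin or ionization of the allylic ester.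

   The fallback is a carbodiimide coupling with a fluoride-labile mono-protected malonic acid, followed by deprotection under non-acidic conditions. It sets out from 3 (with 4 as the malonyl source) and comes back to the route at 6.
   - Meldrum's acid 4 is opened with 2-(trimethylsilyl)ethanol (toluene, 90 °C) to 2-(trimethylsilyl)ethyl hydrogen malonate F12.
   - DCC and cat. DMAP (CH2Cl2, 0 °C) couple it with 3 to the mixed diester trixagyl 2-(trimethylsilyl)ethyl malonate F13.
   - TBAF (THF, 0 °C) cleaves the silylethyl ester by β-elimination, and acidification to pH 3–4 with cold citric acid gives 6.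

**Further compounds**
F1 | step 1 | (E)-geranylacetone, (5E)-6,10-dimethylundeca-5,9-dien-2-one | CC(C)=CCC/C(C)=C/CCC(C)=O
F2 | step 1 | (S)-γ-dihydroionone, 4-[(1S)-2,2-dimethyl-6-methylidenecyclohexyl]butan-2-one | C=C1CCCC(C)(C)[C@@H]1CCC(C)=O
F3 | step 1 | diethyl 4-[(1S)-2,2-dimethyl-6-methylidenecyclohexyl]but-1-en-2-yl phosphate | C=C1CCCC(C)(C)[C@@H]1CCC(=C)OP(=O)(OCC)OCC
F4 | step 1 | (2S)-2-(but-3-yn-1-yl)-1,1-dimethyl-3-methylidenecyclohexane | C=C1CCCC(C)(C)[C@@H]1CCC#C
F5 | step 1 | [(1E)-4-[(1S)-2,2-dimethyl-6-methylidenecyclohexyl]-2-methylbut-1-en-1-yl]dimethylalane | C=C1CCCC(C)(C)[C@@H]1CC/C(C)=C/[Al](C)C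
F6 | step 1 | (2S)-2-[(3E)-4-iodo-3-methylbut-3-en-1-yl]-1,1-dimethyl-3-methylidenecyclohexane | C=C1CCCC(C)(C)[C@@H]1CC/C(C)=C/I
F7 | step 1 | [4-(trimethylsilyl)but-3-yn-1-yl]zinc bromide | C[Si](C)(C)C#CCC[Zn]Br
F8 | step 1 | {(5E)-8-[(1S)-2,2-dimethyl-6-methylidenecyclohexyl]-6-methyloct-5-en-1-yn-1-yl}trimethylsilane | C=C1CCCC(C)(C)[C@@H]1CC/C(C)=C/CCC#C[Si](C)(C)C
F9 | step 1 | (2S)-1,1-dimethyl-3-methylidene-2-[(3E)-3-methyloct-3-en-7-yn-1-yl]cyclohexane | C=C1CCCC(C)(C)[C@@H]1CC/C(C)=C/CCC#C
F10 | step 1 | [(1E,5E)-8-[(1S)-2,2-dimethyl-6-methylidenecyclohexyl]-2,6-dimethylocta-1,5-dien-1-yl]dimethylalane | C=C1CCCC(C)(C)[C@@H]1CC/C(C)=C/CC/C(C)=C/[Al](C)C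
F11 | step 1 | lithium butyl[(1E,5E)-8-[(1S)-2,2-dimethyl-6-methylidenecyclohexyl]-2,6-dimethylocta-1,5-dien-1-yl]dimethylalanate | [Li+].C=C1CCCC(C)(C)[C@@H]1CC/C(C)=C/CC/C(C)=C/[Al-](C)(C)CCCC
F12 | step 2 | 3-oxo-3-[2-(trimethylsilyl)ethoxy]propanoic acid | C[Si](C)(C)CCOC(=O)CC(=O)O
F13 | step 2 | 1-[(2E,6E)-9-[(1S)-2,2-dimethyl-6-methylidenecyclohexyl]-3,7-dimethylnona-2,6-dien-1-yl] 3-[2-(trimethylsilyl)ethyl] propanedioate | C=C1CCCC(C)(C)[C@@H]1CC/C(C)=C/CC/C(C)=C/COC(=O)CC(=O)OCC[Si](C)(C)C
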